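**Retrosynthetic overview**

1. Labels: labdane numbering C1–C20 for the diterpene; C1'–C6' for ring D (C1' quaternary and chromone-bearing, C2' C=O, C3' H, C4' OMe, C5' C=O, C6' H); rings A/B = decalin, ring C = cyclohexene (C12–C15, C6', C1'), rings E/F = chromone. Enabling feature: ring D is a cyclohex-2-ene-1,4-dione whose C1' is quaternary, i.e. the blocked keto tautomer of a hydroquinone that cannot aromatize. C2'–C5' can therefore come from a methoxycyclobutenone, and the C1'–C6' fusion bond from a tetrasubstituted C=C of ring C.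
2. Ring D (last): Moore ring expansion of a 4-(cyclohexa-1,4-dienyl)-4-hydroxy-3-methoxycyclobutenone (4π opening, 6π closure C2'–C1', tautomerization) sets C1' and C6'.
3. The carbinol comes from the ring-C alkenyl iodide (I on C6') by iodine–magnesium exchange and addition to methyl semisquarate. The chromone (ring E) is closed before that on the C1' carboxyl, by Claisen acylation of bis-silylated phloroacetophenone and cyclodehydration.
4. Ring C: catalytic enantioselective Diels–Alder reaction of (12E)-labda-8(17),12,14-triene (7β,18-bis-silyl ether) with 3-iodopropynal; this sets C12 and places I on C6' and CHO on C1'.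
5. Triene from levopimaric acid (supplies C4, C5, C9, C10): ozonolysis to C8 ketone and C12 aldehyde, methylenation, C7 allylic oxidation then oxidation/Luche reduction (7β), two Wittig olefinations. Ring order: A/B and F bought; C (step 14); E (step 18); D (step 21).

Key step: step 21

Assumption: levopimaric acid is taken as a purchasable resin acid, and the enantiomer of the oxazaborolidinium catalyst of step 14 that leads to 12R is assigned by a test reaction.

TBS = tert-butyldimethylsilyl. "Lab-methyl" = C11H2 carrying the 7β,18-bis(TBSO)-8(17)-methylene decalin of compound 13.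

**Step 1**
Reactants: 1 levopimaric acid
Product: 2 levopimarol (abieta-8(14),12-dien-18-ol)
Conditions: LiAlH4, THF, 0 °C → rt
Reagents that add atoms: none
Why: LiAlH4 reduces the hindered C18 carboxylic acid to the primary alcohol without touching the homoannular diene (hydride reduction); C4, C5, C9 and C10 are carried over from 1.

**Step 2**
Reactants: 2 levopimarol
Product: 3 18-O-TBS-levopimarol
Conditions: TBSCl, imidazole, DMF, rt
Reagents that add atoms: tert-butyldimethylsilyl chloride, CC(C)(C)[Si](C)(C)Cl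
Why: Silyl ether formation at the only hydroxyl protects C18–OH for the oxidations that follow.

**Step 3**
Reactants: 3 18-O-TBS-levopimarol
Product: 5 12,12-dimethoxy-18-(TBSO)-13,14,15,16,17-pentanorlabdan-8-one, via keto aldehyde 4 (not isolated)
Conditions: O3, CH2Cl2/MeOH, −78 °C; Me2S, −78 °C → rt; then HC(OMe)3, CeCl3·7H2O (cat.), MeOH, 0 °C
Reagents that add atoms: ozone, [O-][O+]=O; trimethyl orthoformate, COC(OC)OC
Why: Exhaustive ozonolysis of the 8(14),12-diene should excise C13–C17 as 3-methyl-2-oxobutanal and leave the C8 ketone and C12 aldehyde, and CeCl3-catalysed acetalization then takes only the unhindered aldehyde (ozonolysis, chemoselective acetal formation); C9 keeps its stable equatorial side chain.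

**Step 4**
Reactants: 5 keto acetal
Product: 6 12,12-dimethoxy-18-(TBSO)-13,14,15,16-tetranorlabd-8(17)-ene
Conditions: Ph3PCH3Br, KOtBu, toluene, 90 °C
Reagents that add atoms: methyltriphenylphosphonium bromide, [Br-].C[P+](c1ccccc1)(c1ccccc1)c1ccccc1
Why: Wittig methylenation of the hindered C8 ketone installs C17, and the base can only equilibrate C9 toward the equatorial configuration already present.

**Step 5**
Reactants: 6 methylene acetal
Product: 7 12,12-dimethoxy-18-(TBSO)-13,14,15,16-tetranorlabd-8(17)-en-7α-ol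
Conditions: SeO2 (cat.), t-BuOOH, CH2Cl2, rt
Reagents that add atoms: tert-butyl hydroperoxide, CC(C)(C)OO
Why: SeO2 allylic hydroxylation (ene reaction, then 2,3-sigmatropic shift) should attack the ring CH2 at C7 in preference to the C9 methine and deliver oxygen axially (7α); this configuration is corrected in steps 6 and 7.

**Step 6**
Reactants: 7 7α-alcohol
Product: 8 12,12-dimethoxy-18-(TBSO)-13,14,15,16-tetranorlabd-8(17)-en-7-one
Conditions: Dess–Martin periodinane, NaHCO3, CH2Cl2, 0 °C; crude used at once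
Reagents that add atoms: none
Why: Dess–Martin oxidation gives the exocyclic enone under non-basic conditions, which should avoid migration of the double bond to C8–C9.

**Step 7**
Reactants: 8 enone
Product: 9 12,12-dimethoxy-18-(TBSO)-13,14,15,16-tetranorlabd-8(17)-en-7β-ol
Conditions: NaBH4, CeCl3·7H2O, MeOH, −40 °C
Reagents that add atoms: none
Why: Luche 1,2-reduction: hydride should attack the C7 carbonyl along the axial (α) trajectory, so the new stereocenter C7 carries the equatorial 7β-hydroxyl (7S).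

**Step 8**
Reactants: 9 7β-alcohol
Product: 10 7β,18-bis(TBSO)-12,12-dimethoxy-13,14,15,16-tetranorlabd-8(17)-ene
Conditions: TBSCl, imidazole, DMF, 40 °C
Reagents that add atoms: tert-butyldimethylsilyl chloride, CC(C)(C)[Si](C)(C)Cl
Why: Silyl ether formation at the secondary allylic alcohol; the acetal is inert to TBSCl/imidazole.

**Step 9**
Reactants: 10 bis-silyl acetal
Product: 11 7β,18-bis(TBSO)-13,14,15,16-tetranorlabd-8(17)-en-12-al
Conditions: Et3SiOTf, 2,4,6-collidine, CH2Cl2, 0 °C; then H2O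
Reagents that add atoms: water, O
Why: Silyl triflate/collidine cleavage of the dimethyl acetal goes through a collidinium intermediate that water hydrolyses, so the aldehyde is released without acid strong enough to touch the silyl ethers or the allylic system.

**Step 10**
Reactants: 11 aldehyde
Product: 12 (12E)-7β,18-bis(TBSO)-15-norlabda-8(17),12-dien-14-al
Conditions: Ph3P=C(CH3)CHO, toluene, 90 °C
Reagents that add atoms: 2-(triphenylphosphoranylidene)propanal, CC(C=O)=P(c1ccccc1)(c1ccccc1)c1ccccc1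
Why: Wittig olefination with the formyl-stabilized ylide is selective for the (E)-trisubstituted C12=C13 enal.

**Step 11**
Reactants: 12 enal
Product: 13 (12E)-7β,18-bis(TBSO)labda-8(17),12,14-triene
Conditions: Ph3PCH3Br, KN(SiMe3)2, THF, −78 → 0 °C
Reagents that add atoms: methyltriphenylphosphonium bromide, [Br-].C[P+](c1ccccc1)(c1ccccc1)c1ccccc1
Why: Wittig methylenation of the enal gives the terminal vinyl group without disturbing the (E)-C12=C13 geometry.

**Step 12**
Reactants: 14 prop-2-yn-1-ol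
Product: 15 3-iodoprop-2-yn-1-ol
Conditions: N-iodosuccinimide, AgNO3 (10 mol %), acetone, rt, dark
Reagents that add atoms: N-iodosuccinimide, O=C1CCC(=O)N1I
Why: Silver-catalysed electrophilic iodination of the terminal alkyne C–H.

**Step 13**
Reactants: 15 3-iodoprop-2-yn-1-ol
Product: 16 3-iodoprop-2-ynal
Conditions: MnO2 (activated, excess), CH2Cl2, rt; filtered solution used directly
Reagents that add atoms: none
Why: MnO2 oxidizes the propargylic alcohol to the ynal without over-oxidation.

**Step 14**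
Reactants: 13 labdatriene; 16 3-iodoprop-2-ynal
Product: 17 (6R)-2-iodo-5-methyl-6-(Lab-methyl)cyclohexa-1,4-diene-1-carbaldehyde (ring carbons 1 = C1'; 2 = C6'; 6 = C12)
Conditions: B-(o-tolyl)oxazaborolidine from α,α-diphenylprolinol (20 mol %; enantiomer chosen for the 12R configuration of 17), Tf2NH (18 mol %), CH2Cl2, −78 °C
Reagents that add atoms: none
Why: Diels–Alder reaction of the (E)-diene with the Lewis-acid-bound ynal: the unsubstituted terminus C15 should bond to the iodine-bearing β-carbon (C6') and C12 to the formyl-bearing carbon (C1'), the "ortho" orientation of a 1-substituted diene, while the new stereocenter C12 (12R) is set by the chiral oxazaborolidinium cation, which screens one face of the coordinated aldehyde and so dictates which diene face is presented, the remote decalin exerting little bias.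

**Step 15**
Reactants: 17 iodo aldehyde
Product: 18 (6R)-2-iodo-5-methyl-6-(Lab-methyl)cyclohexa-1,4-diene-1-carboxylic acid
Conditions: NaClO2, NaH2PO4, 2-methylbut-2-ene, t-BuOH/H2O, 0 °C
Reagents that add atoms: sodium chlorite, [Na+].[O-]Cl=O
Why: Pinnick oxidation converts the hindered enal to the acid while the scavenger protects the alkenes and the skipped diene from hypochlorite.

**Step 16**
Reactants: 19 2',4',6'-trihydroxyacetophenone
Product: 20 1-[2-hydroxy-4,6-bis(TBSO)phenyl]ethanone
Conditions: TBSCl (2.1 equiv), imidazole, CH2Cl2/DMF, 0 °C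
Reagents that add atoms: tert-butyldimethylsilyl chloride, CC(C)(C)[Si](C)(C)Cl
Why: Silylation takes the para and one ortho hydroxyl; the remaining ortho hydroxyl is hydrogen-bonded to the ketone and should stay free (selective phenol protection).

**Step 17**
Reactants: 18 iodo acid; 20 silylated acetophenone
Product: 22 1-[2-hydroxy-4,6-bis(TBSO)phenyl]-3-[(6R)-2-iodo-5-methyl-6-(Lab-methyl)cyclohexa-1,4-dien-1-yl]propane-1,3-dione, via acid chloride 21 (not isolated)
Conditions: 18, Me2C=C(Cl)NMe2, CH2Cl2, 0 °C; added to 20 (2.2 equiv) + LiN(SiMe3)2 (4.4 equiv), THF, −78 → −20 °C; aq NH4Cl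
Reagents that add atoms: none
Why: Claisen-type C-acylation of the ketone dianion by the acid chloride (the 1,3-diketone of a Baker–Venkataraman chromone synthesis) should be far faster at −78 °C than attack at the hindered C6'–I carbon or γ-deprotonation.

**Step 18**
Reactants: 22 diketone
Product: 23 5,7-bis(TBSO)-2-[(6R)-2-iodo-5-methyl-6-(Lab-methyl)cyclohexa-1,4-dien-1-yl]-4H-chromen-4-one
Conditions: TsOH·H2O (10 mol %), toluene, 4 Å molecular sieves, 50 °C
Reagents that add atoms: none
Why: Acid-catalysed cyclodehydration: the free ortho hydroxyl adds to the distal carbonyl and loss of water closes the pyranone ring E.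

**Step 19**
Reactants: 24 dimethyl squarate
Product: 26 3-methoxycyclobut-3-ene-1,2-dione (methyl semisquarate), via hydroxy dimethoxy cyclobutenone 25 (not isolated)
Conditions: LiAlH(OtBu)3, THF, −78 °C; then 6 M HCl, CH2Cl2, 0 °C
Reagents that add atoms: none
Why: Hydride adds to one carbonyl of the squarate, and acid-promoted ionization and hydrolysis of the hydroxy enol ether then expels methanol (1,2-reduction, then elimination).

**Step 20**
Reactants: 23 iodo chromone; 26 methyl semisquarate
Product: 28 4-{(3R)-2-[5,7-bis(TBSO)-4-oxo-4H-chromen-2-yl]-4-methyl-3-(Lab-methyl)cyclohexa-1,4-dien-1-yl}-4-hydroxy-3-methoxycyclobut-2-en-1-one (both carbinol epimers), via alkenylmagnesium chloride 27 (not isolated)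
Conditions: i-PrMgCl·LiCl (1.1 equiv), THF, −78 °C; then 26 (1.5 equiv), −78 °C; aq NH4Cl at −78 °C
Reagents that add atoms: none
Why: Iodine–magnesium exchange should be fast on the electron-poor alkenyl iodide at −78 °C, where the vinylogous-ester carbonyl of the chromone is inert, and the alkenylmagnesium adds 1,2 to the more electrophilic carbonyl of 26 (the one next to C–OMe), which fixes the methoxy group at C4'; the carbinol centre forms as a mixture of no consequence.

**Step 21**
Reactants: 28 cyclobutenone carbinol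
Product: 31 7,18,5'',7''-tetrakis-O-TBS-dichrostachine A (5'',7'' = chromone oxygens), via dienylketene 29 (not isolated), via dienol 30 (not isolated)
Conditions: toluene (0.01 M, degassed), 110 °C
Reagents that add atoms: none
Why: Heating opens the cyclobutenone by conrotatory 4π-electrocyclic cleavage of the C5'–C2' bond to dienylketene 29, the hydroxyl rotating outward so that the cyclohexadienyl group turns inward and ketene carbon C2' is held over C1'; a thermal disrotatory 6π-electrocyclization then forms the C2'–C1' bond and closes ring D as the six-membered dienol 30, which cannot aromatize because C1' is quaternary and instead tautomerizes to the ene-1,4-dione 31. The closest known reaction type is the Moore rearrangement of 4-alkenyl-4-hydroxycyclobutenones to hydroquinones and quinones, here ended at a fully substituted alkene carbon. C1' (S) is controlled by the adjacent stereocenter C12: the ketene should add to the face of the C6'=C1' bond anti to the C11 methylene and its decalin, which leaves the chromone cis to C11. C6' (R) is set in the tautomerization, by protonation of the enol on the convex face (syn to the chromone, away from the folded ring C), which gives the cis ring fusion. The step needs outward torquoselectivity of the hydroxyl (secured by its donor character, the usual preference of 4-hydroxycyclobutenones) and closure onto C1' in preference to lactonization or 2+2 addition (secured by the Z relation of ketene and alkene that this rotation creates); the position of the methoxy group is already fixed by the regiochemistry of step 20.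

**Step 22**
Reactants: 31 tetrakis-O-TBS-dichrostachine A
Product: 32 dichrostachine A
Conditions: HF·pyridine, pyridine/THF, 0 °C → rt
Reagents that add atoms: none
Why: Fluoride cleaves the two aryl and two alkyl silyl ethers (global desilylation) under buffered conditions that should leave the vinylogous ester, the ene-dione and the allylic alcohol intact.

**Compound list**

1 | levopimaric acid (abieta-8(14),12-dien-18-oic acid) | C1=C2CC[C@H]3[C@](C)(C(=O)O)CCC[C@]3(C)[C@H]2CC=C1C(C)C | starting material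
2 | levopimarol (abieta-8(14),12-dien-18-ol) | C1=C2CC[C@H]3[C@](C)(CO)CCC[C@]3(C)[C@H]2CC=C1C(C)C | intermediate
3 | 18-O-TBS-levopimarol | C1=C2CC[C@H]3[C@](C)(CO[Si](C)(C)C(C)(C)C)CCC[C@]3(C)[C@H]2CC=C1C(C)C | intermediate
4 | 18-(TBSO)-8-oxo-13,14,15,16,17-pentanorlabdan-12-al (not isolated) | O=C1CC[C@H]2[C@](C)(CO[Si](C)(C)C(C)(C)C)CCC[C@]2(C)[C@H]1CC=O | intermediate
5 | 12,12-dimethoxy-18-(TBSO)-13,14,15,16,17-pentanorlabdan-8-one | O=C1CC[C@H]2[C@](C)(CO[Si](C)(C)C(C)(C)C)CCC[C@]2(C)[C@H]1CC(OC)OC | intermediate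
6 | 12,12-dimethoxy-18-(TBSO)-13,14,15,16-tetranorlabd-8(17)-ene | C=C1CC[C@H]2[C@](C)(CO[Si](C)(C)C(C)(C)C)CCC[C@]2(C)[C@H]1CC(OC)OC | intermediate
7 | 12,12-dimethoxy-18-(TBSO)-13,14,15,16-tetranorlabd-8(17)-en-7α-ol | C=C1[C@H](O)C[C@H]2[C@](C)(CO[Si](C)(C)C(C)(C)C)CCC[C@]2(C)[C@H]1CC(OC)OC | intermediate
8 | 12,12-dimethoxy-18-(TBSO)-13,14,15,16-tetranorlabd-8(17)-en-7-one | C=C1C(=O)C[C@H]2[C@](C)(CO[Si](C)(C)C(C)(C)C)CCC[C@]2(C)[C@H]1CC(OC)OC | intermediate
9 | 12,12-dimethoxy-18-(TBSO)-13,14,15,16-tetranorlabd-8(17)-en-7β-ol | C=C1[C@@H](O)C[C@H]2[C@](C)(CO[Si](C)(C)C(C)(C)C)CCC[C@]2(C)[C@H]1CC(OC)OC | intermediate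
10 | 7β,18-bis(TBSO)-12,12-dimethoxy-13,14,15,16-tetranorlabd-8(17)-ene | C=C1[C@@H](O[Si](C)(C)C(C)(C)C)C[C@H]2[C@](C)(CO[Si](C)(C)C(C)(C)C)CCC[C@]2(C)[C@H]1CC(OC)OC | intermediate
11 | 7β,18-bis(TBSO)-13,14,15,16-tetranorlabd-8(17)-en-12-al | C=C1[C@@H](O[Si](C)(C)C(C)(C)C)C[C@H]2[C@](C)(CO[Si](C)(C)C(C)(C)C)CCC[C@]2(C)[C@H]1CC=O | intermediate
12 | (12E)-7β,18-bis(TBSO)-15-norlabda-8(17),12-dien-14-al | C=C1[C@@H](O[Si](C)(C)C(C)(C)C)C[C@H]2[C@](C)(CO[Si](C)(C)C(C)(C)C)CCC[C@]2(C)[C@H]1C/C=C(C)/C=O | intermediate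
13 | (12E)-7β,18-bis(TBSO)labda-8(17),12,14-triene | C=C1[C@@H](O[Si](C)(C)C(C)(C)C)C[C@H]2[C@](C)(CO[Si](C)(C)C(C)(C)C)CCC[C@]2(C)[C@H]1C/C=C(C)/C=C | intermediate
14 | prop-2-yn-1-ol | C#CCO | starting material
15 | 3-iodoprop-2-yn-1-ol | OCC#CI | intermediate
16 | 3-iodoprop-2-ynal | O=CC#CI | intermediate
17 | (6R)-2-iodo-5-methyl-6-(Lab-methyl)cyclohexa-1,4-diene-1-carbaldehyde (12R) | C=C1[C@@H](O[Si](C)(C)C(C)(C)C)C[C@H]2[C@](C)(CO[Si](C)(C)C(C)(C)C)CCC[C@]2(C)[C@H]1C[C@@H]1C(C)=CCC(I)=C1C=O | intermediate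
18 | (6R)-2-iodo-5-methyl-6-(Lab-methyl)cyclohexa-1,4-diene-1-carboxylic acid | C=C1[C@@H](O[Si](C)(C)C(C)(C)C)C[C@H]2[C@](C)(CO[Si](C)(C)C(C)(C)C)CCC[C@]2(C)[C@H]1C[C@@H]1C(C)=CCC(I)=C1C(=O)O | intermediate
19 | 2',4',6'-trihydroxyacetophenone | CC(=O)c1c(O)cc(O)cc1O | starting material
20 | 1-[2-hydroxy-4,6-bis(TBSO)phenyl]ethanone | CC(=O)c1c(O)cc(O[Si](C)(C)C(C)(C)C)cc1O[Si](C)(C)C(C)(C)C | intermediate
21 | (6R)-2-iodo-5-methyl-6-(Lab-methyl)cyclohexa-1,4-diene-1-carbonyl chloride (not isolated) | C=C1[C@@H](O[Si](C)(C)C(C)(C)C)C[C@H]2[C@](C)(CO[Si](C)(C)C(C)(C)C)CCC[C@]2(C)[C@H]1C[C@@H]1C(C)=CCC(I)=C1C(=O)Cl | intermediate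
22 | 1-[2-hydroxy-4,6-bis(TBSO)phenyl]-3-[(6R)-2-iodo-5-methyl-6-(Lab-methyl)cyclohexa-1,4-dien-1-yl]propane-1,3-dione | C=C1[C@@H](O[Si](C)(C)C(C)(C)C)C[C@H]2[C@](C)(CO[Si](C)(C)C(C)(C)C)CCC[C@]2(C)[C@H]1C[C@@H]1C(C)=CCC(I)=C1C(=O)CC(=O)c1c(O)cc(O[Si](C)(C)C(C)(C)C)cc1O[Si](C)(C)C(C)(C)C | intermediate
23 | 5,7-bis(TBSO)-2-[(6R)-2-iodo-5-methyl-6-(Lab-methyl)cyclohexa-1,4-dien-1-yl]-4H-chromen-4-one | C=C1[C@@H](O[Si](C)(C)C(C)(C)C)C[C@H]2[C@](C)(CO[Si](C)(C)C(C)(C)C)CCC[C@]2(C)[C@H]1C[C@@H]1C(C)=CCC(I)=C1c1cc(=O)c2c(O[Si](C)(C)C(C)(C)C)cc(O[Si](C)(C)C(C)(C)C)cc2o1 | intermediate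
24 | dimethyl squarate (3,4-dimethoxycyclobut-3-ene-1,2-dione) | COC1=C(OC)C(=O)C1=O | starting material
25 | 4-hydroxy-2,3-dimethoxycyclobut-2-en-1-one (not isolated) | COC1=C(OC)C(=O)C1O | intermediate
26 | 3-methoxycyclobut-3-ene-1,2-dione (methyl semisquarate) | COC1=CC(=O)C1=O | intermediate
27 | C6'-magnesium chloride derived from 23 (not isolated) | C=C1[C@@H](O[Si](C)(C)C(C)(C)C)C[C@H]2[C@](C)(CO[Si](C)(C)C(C)(C)C)CCC[C@]2(C)[C@H]1C[C@@H]1C(C)=CCC([Mg]Cl)=C1c1cc(=O)c2c(O[Si](C)(C)C(C)(C)C)cc(O[Si](C)(C)C(C)(C)C)cc2o1 | intermediate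
28 | 4-{(3R)-2-[5,7-bis(TBSO)-4-oxo-4H-chromen-2-yl]-4-methyl-3-(Lab-methyl)cyclohexa-1,4-dien-1-yl}-4-hydroxy-3-methoxycyclobut-2-en-1-one (carbinol epimers) | C=C1[C@@H](O[Si](C)(C)C(C)(C)C)C[C@H]2[C@](C)(CO[Si](C)(C)C(C)(C)C)CCC[C@]2(C)[C@H]1C[C@@H]1C(C)=CCC(C2(O)C(OC)=CC2=O)=C1c1cc(=O)c2c(O[Si](C)(C)C(C)(C)C)cc(O[Si](C)(C)C(C)(C)C)cc2o1 | intermediate
29 | dienylketene: (Z)-4-hydroxy-3-methoxy-4-(ring-C dienyl)buta-1,3-dien-1-one (not isolated) | C=C1[C@@H](O[Si](C)(C)C(C)(C)C)C[C@H]2[C@](C)(CO[Si](C)(C)C(C)(C)C)CCC[C@]2(C)[C@H]1C[C@@H]1C(C)=CCC(/C(O)=C(OC)\C=C=O)=C1c1cc(=O)c2c(O[Si](C)(C)C(C)(C)C)cc(O[Si](C)(C)C(C)(C)C)cc2o1 | intermediate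
30 | ring-D dienol: 5'-hydroxy-4'-methoxy-cyclohexa-3',5'-dien-2'-one tautomer of 31 (not isolated) | C=C1[C@@H](O[Si](C)(C)C(C)(C)C)C[C@H]2[C@](C)(CO[Si](C)(C)C(C)(C)C)CCC[C@]2(C)[C@H]1C[C@@H]1C(C)=CCC2=C(O)C(OC)=CC(=O)[C@@]12c1cc(=O)c2c(O[Si](C)(C)C(C)(C)C)cc(O[Si](C)(C)C(C)(C)C)cc2o1 | intermediate
31 | 7,18,5'',7''-tetrakis-O-TBS-dichrostachine A (12R,1'S,6'R) | C=C1[C@@H](O[Si](C)(C)C(C)(C)C)C[C@H]2[C@](C)(CO[Si](C)(C)C(C)(C)C)CCC[C@]2(C)[C@H]1C[C@@H]1C(C)=CC[C@H]2C(=O)C(OC)=CC(=O)[C@@]12c1cc(=O)c2c(O[Si](C)(C)C(C)(C)C)cc(O[Si](C)(C)C(C)(C)C)cc2o1 | intermediate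
32 | dichrostachine A | C=C1[C@@H](O)C[C@H]2[C@](C)(CO)CCC[C@]2(C)[C@H]1C[C@@H]1C(C)=CC[C@H]2C(=O)C(OC)=CC(=O)[C@@]12c1cc(=O)c2c(O)cc(O)cc2o1 | target

**Step count and risks**

Total: 22 steps. Longest linear sequence: 18 steps (steps 1–11, 14, 15, 17, 18, 20, 21, 22) from levopimaric acid.

The three steps most likely to fail:

Step 14. The catalyst may not override the negligible facial bias of the diene (poor selectivity at C12), or the "ortho" orientation may be eroded by the C13 methyl group. Fallback from 13, rejoining at 17: methyl propiolate is iodinated (N-iodosuccinimide, AgNO3) to methyl 3-iodopropiolate F1. Uncatalysed thermal cycloaddition of F1 with 13 (toluene, 80 °C) should give the methyl ester F2 together with its C12 epimer, and the two are separated by preparative chromatography. Reduction of the 12R ester with i-Bu2AlH (CH2Cl2, −78 °C) gives the allylic alcohol F3, and Dess–Martin oxidation returns aldehyde 17. Stereocontrol by catalyst is thus replaced by separation of diastereomers.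

Step 20. The organomagnesium reagent may attack the chromone, the exchange may be incomplete, or addition to the semisquarate may go 1,4 or to the wrong carbonyl. Fallback from 23, rejoining at 28: a Nozaki–Hiyama–Kishi coupling (CrCl2 in excess, NiCl2 catalytic, DMF/THF, rt) in the presence of 26. The alkenylchromium species formed from the C6'–I bond tolerates ketones and vinylogous esters and should add in Barbier fashion only to the strained, aldehyde-like carbonyl of 26, giving 28 directly. No new compound is made on the way (F0).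

Step 21. The ketene may be captured by the free carbinol hydroxyl (lactonization after inward rotation), or the dienol may be protonated on the wrong face (trans ring fusion). Fallback from 28, rejoining at 31: the carbinol is silylated (N-trimethylsilylimidazole, CH2Cl2, 0 °C) to the trimethylsilyl ether F4, which removes the free hydroxyl and reinforces outward rotation. Thermolysis (toluene, 110 °C) should stop at the stable ring-D silyl dienol ether F5. Hydrolysis of F5 under kinetic control (citric acid, wet THF, 0 °C) protonates C6' from the convex face and gives 31; ring closure and the stereo-determining protonation are thereby separated.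

**Further compounds**

F1 | step 14 | methyl 3-iodopropiolate | COC(=O)C#CI
F2 | step 14 | methyl (6R)-2-iodo-5-methyl-6-(Lab-methyl)cyclohexa-1,4-diene-1-carboxylate | C=C1[C@@H](O[Si](C)(C)C(C)(C)C)C[C@H]2[C@](C)(CO[Si](C)(C)C(C)(C)C)CCC[C@]2(C)[C@H]1C[C@@H]1C(C)=CCC(I)=C1C(=O)OC
F3 | step 14 | [(6R)-2-iodo-5-methyl-6-(Lab-methyl)cyclohexa-1,4-dien-1-yl]methanol | C=C1[C@@H](O[Si](C)(C)C(C)(C)C)C[C@H]2[C@](C)(CO[Si](C)(C)C(C)(C)C)CCC[C@]2(C)[C@H]1C[C@@H]1C(C)=CCC(I)=C1CO
F0 | step 20 | none | none
F4 | step 21 | trimethylsilyl ether of carbinol 28 | C=C1[C@@H](O[Si](C)(C)C(C)(C)C)C[C@H]2[C@](C)(CO[Si](C)(C)C(C)(C)C)CCC[C@]2(C)[C@H]1C[C@@H]1C(C)=CCC(C2(O[Si](C)(C)C)C(OC)=CC2=O)=C1c1cc(=O)c2c(O[Si](C)(C)C(C)(C)C)cc(O[Si](C)(C)C(C)(C)C)cc2o1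
F5 | step 21 | ring-D 5'-trimethylsilyl dienol ether of 31 | C=C1[C@@H](O[Si](C)(C)C(C)(C)C)C[C@H]2[C@](C)(CO[Si](C)(C)C(C)(C)C)CCC[C@]2(C)[C@H]1C[C@@H]1C(C)=CCC2=C(O[Si](C)(C)C)C(OC)=CC(=O)[C@@]12c1cc(=O)c2c(O[Si](C)(C)C(C)(C)C)cc(O[Si](C)(C)C(C)(C)C)cc2o1
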